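**Retrosynthetic overview** (germacrane numbering, C1–C15; lactone C12, O on C8)
1. Target ⇒ seco lactol/allylic bromide 17. The C7–C8 bond closes the ten-membered carbocycle first, and the γ-lactone closes second in the same operation (chromium-mediated macro-allylation, then lactonisation).
2. 17 ⇒ triene ester 14 + methyl 2-(bromomethyl)acrylate (C7=C11 by cross-metathesis); the C15 ester comes from 2-hydroxyisobutyric acid.
3. 14 ⇒ three-component anti-carbomagnesiation: Grignard 9 (C1–C3, C8–C10, C14) + propargyl alcohol (C4, C5, C15) + allyl bromide (C6, C7); this fixes the C4=C5 geometry.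
4. 9 ⇒ acetal ester 4 ⇒ 4-methoxybenzyl alcohol by Birch reduction and ozonolytic unzipping of the enol ether. The benzene ring is the template for the ring-cis C1=C10 alkene, supplies C14–OH, and differentiates C3 (ester) from C8 (aldehyde, masked with the C14 hydroxyl as a cyclic acetal).

The ligand enantiomer of step 9 is chosen to deliver the (7R,8S) series; the sense is checked in the first run.

**Step 1**
Reactants: 1 4-methoxybenzyl alcohol
Product: 2 (4-methoxycyclohexa-1,4-dien-1-yl)methanol
Conditions: Li (4 equiv), NH3(l)/THF, t-BuOH (4 equiv), −78 → −33 °C; NH4Cl(s) only after the blue colour has gone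
Reagents that add atoms: none
Why: Birch reduction of the anisole ring gives the 1,4-diene with the methoxy and the alkyl group each on a double bond, and the benzylic oxygen, carried as its lithium alkoxide with t-BuOH as the only proton source, is not lost by hydrogenolysis; the future C10=C1 alkene is now held cis inside a six-membered ring.

**Step 2**
Reactants: 2 (4-methoxycyclohexa-1,4-dien-1-yl)methanol
Product: 4 methyl (3E)-3-(5-methoxyoxolan-3-ylidene)propanoate, via lactol ester 3 (not isolated)
Conditions: O3 (1.0 equiv, Sudan red 7B end point), CH2Cl2/MeOH 4:1, NaHCO3, −78 °C; Me2S, −78 → 23 °C; filter; PPTS (5 mol%), MeOH, 3 Å sieves, 0 → 23 °C; Et3N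
Reagents that add atoms: ozone, O=[O+][O-]; methanol, CO
Why: Chemoselective ozonolysis of the enol ether C=C (much more electron-rich than the trisubstituted allylic-alcohol alkene) unzips the ring into a methyl ester (C3) and an aldehyde (C8) that stay cis across C10=C1, the aldehyde is captured by the C14 hydroxyl as five-membered lactol 3, and acid-catalysed acetalisation fixes it as the methyl acetal (a racemic, temporary stereocentre).

**Step 3**
Reactants: 4 methyl (3E)-3-(5-methoxyoxolan-3-ylidene)propanoate
Product: 5 (3E)-3-(5-methoxyoxolan-3-ylidene)propan-1-ol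
Conditions: LiAlH4 (0.7 equiv), THF, 0 °C; Fieser work-up (H2O, NaOH)
Reagents that add atoms: none
Why: Hydride reduction of the methyl ester to the primary alcohol; the cyclic acetal and the trisubstituted alkene are inert to LiAlH4.

**Step 4**
Reactants: 5 (3E)-3-(5-methoxyoxolan-3-ylidene)propan-1-ol
Product: 6 (4E)-4-(3-bromopropylidene)-2-methoxyoxolane
Conditions: CBr4 (1.3 equiv), PPh3 (1.4 equiv), 2,6-lutidine (0.3 equiv), CH2Cl2, 0 °C
Reagents that add atoms: carbon tetrabromide, BrC(Br)(Br)Br
Why: Appel reaction converts the primary homoallylic alcohol into the bromide under buffered, essentially neutral conditions that the acid-labile acetal tolerates.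

**Step 5**
Reactants: 6 (4E)-4-(3-bromopropylidene)-2-methoxyoxolane; 7 prop-2-yn-1-ol; 8 allyl bromide
Product: 12 (2Z)-2-[(3E)-3-(5-methoxyoxolan-3-ylidene)propyl]hexa-2,5-dien-1-ol, via Grignard reagent 9 (not isolated), via chloromagnesium propargyl alkoxide 10 (not isolated), via alkenylmagnesium chelate 11 (not isolated)
Conditions: 6, Mg, THF, 30 °C; separately 7, i-PrMgCl (1.0 equiv), THF, −20 °C; combine (9 : 10 = 1.2 : 1), CuI (10 mol%), −10 → 23 °C, 16 h; then 8 (2 equiv), 0 → 23 °C; aq NH4Cl/NH3
Reagents that add atoms: none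
Why: Copper-catalysed anti-carbomagnesiation of a propargylic magnesium alkoxide (Duboudin–Jousseaume reaction): the alkyl group adds to the alkyne carbon next to the carbinol, magnesium ends on the terminal carbon cis to the CH2O group in a five-membered chelate, and copper-mediated allylation with retention places C6 cis to C15 and trans to C3, which is the ring-trans C4=C5 geometry of the target.

**Step 6**
Reactants: 12 (2Z)-2-[(3E)-3-(5-methoxyoxolan-3-ylidene)propyl]hexa-2,5-dien-1-ol; 13 2-hydroxy-2-methylpropanoic acid
Product: 14 (2Z)-2-[(3E)-3-(5-methoxyoxolan-3-ylidene)propyl]hexa-2,5-dien-1-yl 2-hydroxy-2-methylpropanoate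
Conditions: 13 (3 equiv), EDC·HCl (3 equiv), DMAP (0.3 equiv), CH2Cl2, 0 → 23 °C
Reagents that add atoms: none
Why: Steglich-type carbodiimide esterification of the only free (primary allylic) hydroxyl, the tertiary hydroxyl of the acid being too hindered to compete; acylating here settles the C15/C14 differentiation because the C14 oxygen is still locked in the acetal.

**Step 7**
Reactants: 14 (2Z)-2-[(3E)-3-(5-methoxyoxolan-3-ylidene)propyl]hexa-2,5-dien-1-yl 2-hydroxy-2-methylpropanoate; 15 methyl 2-(bromomethyl)prop-2-enoate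
Product: 16 methyl (2Z,5Z,9E)-2-(bromomethyl)-6-{[(2-hydroxy-2-methylpropanoyl)oxy]methyl}-9-(5-methoxyoxolan-3-ylidene)nona-2,5-dienoate
Conditions: 15 (6 equiv), second-generation Hoveyda–Grubbs catalyst (2 × 5 mol%), 1,4-benzoquinone (10 mol%), CH2Cl2, 40 °C
Reagents that add atoms: none
Why: Olefin cross-metathesis of the monosubstituted terminal alkene with a 2-substituted acrylate (a partner that does not homodimerise) is selective because the trisubstituted alkenes are inert to the ruthenium carbene, and the geometry of the new enoate is irrelevant since both isomers give the same allylchromium species later.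

**Step 8**
Reactants: 16 methyl (2Z,5Z,9E)-2-(bromomethyl)-6-{[(2-hydroxy-2-methylpropanoyl)oxy]methyl}-9-(5-methoxyoxolan-3-ylidene)nona-2,5-dienoate
Product: 17 methyl (2Z,5Z,9E)-2-(bromomethyl)-6-{[(2-hydroxy-2-methylpropanoyl)oxy]methyl}-9-(5-hydroxyoxolan-3-ylidene)nona-2,5-dienoate
Conditions: 0.1 M HCl, THF/H2O 4:1, 0 °C, 45 min; NaHCO3
Reagents that add atoms: water, O
Why: Acid-catalysed hydrolysis of the 2-alkoxytetrahydrofuran-type acetal (far more labile than the esters) to the lactol, kept cold and short so that the exo-alkylidene lactol does not dehydrate to a furan and the allylic bromide is not solvolysed.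

**Step 9**
Reactants: 17 methyl (2Z,5Z,9E)-2-(bromomethyl)-6-{[(2-hydroxy-2-methylpropanoyl)oxy]methyl}-9-(5-hydroxyoxolan-3-ylidene)nona-2,5-dienoate
Product: 20 [(3aR,5Z,9E,11aS)-10-(hydroxymethyl)-3-methylidene-2-oxo-2,3,3a,4,7,8,11,11a-octahydrocyclodeca[b]furan-6-yl]methyl 2-hydroxy-2-methylpropanoate, via hydroxy aldehyde 18 (not isolated), via macrocyclic hydroxy ester 19 (not isolated)
Conditions: CrCl2 (5 equiv), C2-symmetric 3,6-di-tert-butyl-1,8-bis(4-isopropyl-4,5-dihydrooxazol-2-yl)-9H-carbazole (5.5 equiv, antipode giving 7R,8S), i-Pr2NEt (6 equiv), THF, 23 °C, 1 h; then 17 by syringe pump over 12 h (2 mM final), 23 °C; aq NH4Cl; PPTS (10 mol%), CH2Cl2, 23 °C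
Reagents that add atoms: none
Why: Proposed new method: CrCl2 inserts into the allylic C–Br bond and the ligand-bound allylchromium species adds through its γ-carbon (C7) to the aldehyde of the ring-opened form 18 (the lactol opens under Lewis-acidic trivalent chromium) in a chair-like six-membered transition state inside the pocket of the tridentate ligand, giving the anti (7R,8S) hydroxy ester 19, whose C8 oxygen closes onto the methyl ester to the trans-fused α-methylene lactone while C14–OH is released free; the closest known reaction types are the ligand-controlled enantioselective chromium-mediated 2-(alkoxycarbonyl)allylation of aldehydes (Nozaki–Hiyama–Kishi type, intermolecular) and the ligand-free chromium-mediated Barbier macrocyclisations used to close ten-membered germacranolide rings.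

**Compound list** (4–6, 9, 11, 12, 14, 16 and 17 are racemic at the acetal or lactol carbon, which is destroyed in step 9)

1 | 4-methoxybenzyl alcohol | COc1ccc(CO)cc1 | starting material
2 | (4-methoxycyclohexa-1,4-dien-1-yl)methanol | COC1=CCC(CO)=CC1 | intermediate
3 | methyl (3E)-3-(5-hydroxyoxolan-3-ylidene)propanoate (lactol, formed in situ) | COC(=O)C/C=C1\CC(O)OC1 | intermediate
4 | methyl (3E)-3-(5-methoxyoxolan-3-ylidene)propanoate | COC(=O)C/C=C1\CC(OC)OC1 | intermediate
5 | (3E)-3-(5-methoxyoxolan-3-ylidene)propan-1-ol | OCC/C=C1\CC(OC)OC1 | intermediate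
6 | (4E)-4-(3-bromopropylidene)-2-methoxyoxolane | BrCC/C=C1\CC(OC)OC1 | intermediate
7 | prop-2-yn-1-ol (propargyl alcohol) | C#CCO | starting material
8 | allyl bromide (3-bromoprop-1-ene) | C=CCBr | starting material
9 | [(3E)-3-(5-methoxyoxolan-3-ylidene)propyl]magnesium bromide (formed in situ) | Br[Mg]CC/C=C1\CC(OC)OC1 | intermediate
10 | chloromagnesium prop-2-yn-1-olate (formed in situ) | C#CCO[Mg]Cl | intermediate
11 | 4-[(3E)-3-(5-methoxyoxolan-3-ylidene)propyl]-2,5-dihydro-1,2-oxamagnesole, the cyclic (Z)-alkenylmagnesium alkoxide (formed in situ) | COC1C/C(=C\CCC2=C[Mg]OC2)CO1 | intermediate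
12 | (2Z)-2-[(3E)-3-(5-methoxyoxolan-3-ylidene)propyl]hexa-2,5-dien-1-ol | C=CC/C=C(\CO)CC/C=C1\CC(OC)OC1 | intermediate
13 | 2-hydroxy-2-methylpropanoic acid (2-hydroxyisobutyric acid) | CC(C)(O)C(=O)O | starting material
14 | (2Z)-2-[(3E)-3-(5-methoxyoxolan-3-ylidene)propyl]hexa-2,5-dien-1-yl 2-hydroxy-2-methylpropanoate | C=CC/C=C(\COC(=O)C(C)(C)O)CC/C=C1\CC(OC)OC1 | intermediate
15 | methyl 2-(bromomethyl)prop-2-enoate | C=C(CBr)C(=O)OC | starting material
16 | methyl (2Z,5Z,9E)-2-(bromomethyl)-6-{[(2-hydroxy-2-methylpropanoyl)oxy]methyl}-9-(5-methoxyoxolan-3-ylidene)nona-2,5-dienoate | COC(=O)/C(CBr)=C/C/C=C(\COC(=O)C(C)(C)O)CC/C=C1\CC(OC)OC1 | intermediate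
17 | methyl (2Z,5Z,9E)-2-(bromomethyl)-6-{[(2-hydroxy-2-methylpropanoyl)oxy]methyl}-9-(5-hydroxyoxolan-3-ylidene)nona-2,5-dienoate | COC(=O)/C(CBr)=C/C/C=C(\COC(=O)C(C)(C)O)CC/C=C1\CC(O)OC1 | intermediate
18 | methyl (2Z,5Z,9E)-2-(bromomethyl)-10-(hydroxymethyl)-6-{[(2-hydroxy-2-methylpropanoyl)oxy]methyl}-12-oxododeca-2,5,9-trienoate (open form of 17, formed in situ) | COC(=O)/C(CBr)=C/C/C=C(\COC(=O)C(C)(C)O)CC/C=C(CO)\CC=O | intermediate
19 | methyl 2-[(1R,2S,4E,8Z)-2-hydroxy-4-(hydroxymethyl)-8-{[(2-hydroxy-2-methylpropanoyl)oxy]methyl}cyclodeca-4,8-dien-1-yl]prop-2-enoate (formed in situ) | C=C(C(=O)OC)[C@@H]1[C@@H](O)C/C(CO)=C\CC/C(COC(=O)C(C)(C)O)=C/C1 | intermediate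
20 | [(3aR,5Z,9E,11aS)-10-(hydroxymethyl)-3-methylidene-2-oxo-2,3,3a,4,7,8,11,11a-octahydrocyclodeca[b]furan-6-yl]methyl 2-hydroxy-2-methylpropanoate | C=C1C(=O)O[C@H]2C/C(CO)=C\CC/C(COC(=O)C(C)(C)O)=C/C[C@H]12 | target

**Step count**
Total steps: 9. Longest linear sequence: 9 (from 1; compounds 7, 8, 13 and 15 are bought).

**The three steps most likely to fail**

Step 9 (macrocyclisation) is the weakest point. Three things must go right at once: ring closure against oligomerisation, anti rather than syn addition (ester-substituted allyl metals often prefer syn), and useful enantioselectivity from a ligand never tested on a lactol bearing free hydroxyls. The fallback sets out from 17 and comes back at 20. It gives up asymmetric induction: the ring is closed with CrCl2 alone in THF/DMF at high dilution, the ligand-free Barbier closure that has direct precedent for ten-membered germacranolide rings. This delivers the racemate, that is 19 and 20 together with the enantiomeric hydroxy ester F1 and the enantiomer of the target F2. Compound 20 is then separated from F2 by preparative chromatography on a chiral stationary phase.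

Step 5 (three-component carbomagnesiation) uses a four-step Grignard reagent almost stoichiometrically. Deprotonation of the acetylenic C–H, a slow addition of the primary alkyl group, or loss of alkene geometry through homoallyl/cyclopropylcarbinyl equilibration could each cut the yield. The fallback sets out from 9 and comes back at 12, and builds C4=C5 by olefination instead of carbometalation. Grignard 9 is acylated with 2-[(tert-butyldimethylsilyl)oxy]-N-methoxy-N-methylacetamide (THF, 0 °C) to give the α-silyloxy ketone F3. The salt-free ylide but-3-en-1-ylidene(triphenyl)phosphorane F4, made from (but-3-en-1-yl)triphenylphosphonium bromide and KN(SiMe3)2 at −78 °C, is then added. α-Alkoxy ketones react with non-stabilised ylides to put the CH2O group cis to the new chain, so the product is the (Z)-silyl ether F5. Bu4NF buffered with AcOH removes the silyl group and gives 12.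

Step 7 (cross-metathesis) may stall because 2-substituted acrylates are slow partners, the allylic bromide may poison the ruthenium carbene, and the 1,4-diene can isomerise. The fallback sets out from 14 and comes back at 16, and separates C–C from C–Br bond formation. Compound 14 is cross-metathesised with methyl 2-(hydroxymethyl)prop-2-enoate (same catalyst) to the allylic alcohol F6. An Appel bromination (CBr4, PPh3, CH2Cl2, 0 °C) then converts the primary allylic hydroxyl into the bromide; the tertiary hydroxyl is inert, and the product is 16.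

**Further compounds**
F1 | step 9 | methyl 2-[(1S,2R,4E,8Z)-2-hydroxy-4-(hydroxymethyl)-8-{[(2-hydroxy-2-methylpropanoyl)oxy]methyl}cyclodeca-4,8-dien-1-yl]prop-2-enoate (enantiomer of 19) | C=C(C(=O)OC)[C@H]1[C@H](O)C/C(CO)=C\CC/C(COC(=O)C(C)(C)O)=C/C1
F2 | step 9 | [(3aS,5Z,9E,11aR)-10-(hydroxymethyl)-3-methylidene-2-oxo-2,3,3a,4,7,8,11,11a-octahydrocyclodeca[b]furan-6-yl]methyl 2-hydroxy-2-methylpropanoate (enantiomer of 20) | C=C1C(=O)O[C@@H]2C/C(CO)=C\CC/C(COC(=O)C(C)(C)O)=C/C[C@@H]12
F3 | step 5 | (5E)-1-[(tert-butyldimethylsilyl)oxy]-5-(5-methoxyoxolan-3-ylidene)pentan-2-one | CC(C)(C)[Si](C)(C)OCC(=O)CC/C=C1\CC(OC)OC1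
F4 | step 5 | but-3-en-1-ylidene(triphenyl)phosphorane | C=CCC=P(c1ccccc1)(c1ccccc1)c1ccccc1
F5 | step 5 | tert-butyl({(2Z)-2-[(3E)-3-(5-methoxyoxolan-3-ylidene)propyl]hexa-2,5-dien-1-yl}oxy)dimethylsilane | C=CC/C=C(\CO[Si](C)(C)C(C)(C)C)CC/C=C1\CC(OC)OC1
F6 | step 7 | methyl (2E,5Z,9E)-2-(hydroxymethyl)-6-{[(2-hydroxy-2-methylpropanoyl)oxy]methyl}-9-(5-methoxyoxolan-3-ylidene)nona-2,5-dienoate | COC(=O)/C(CO)=C/C/C=C(\COC(=O)C(C)(C)O)CC/C=C1\CC(OC)OC1
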